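**Retrosynthetic overview**

1. The target (28) ⇐ C‑methylation of 27 ⇐ C‑acylation with (S)‑2‑methylbutanoic acid ⇐ triketone ring T, built on the spiro carbon C6 by C‑acylation of ester 15 with acid chloride 21 (sets C6) and a vinylogous Dieckmann closure.
2. 15 ⇐ bridged lactone 13 ⇐ bromo ester 10: one SmI2 cascade forms both ring‑A bonds, C7–C7a and C5–C4; C5, C6, C7 and one carbonyl come from 2‑(bromomethyl)acrylic acid, tied as an ester to the C1 oxygen.
3. Enabling feature: on cyclopentane ring C the tertiary C1–OH is cis to the C7a–C7 bond and C6 is 1,3 to C7a, so O1, C7a, C7, C6 and a carboxyl carbon on C6 can close a six‑membered lactone (ring B) that forms a 2‑oxabicyclo[3.3.1]nonane with ring A; this temporary ring delivers C7 to C7a, fixes C3a and C4, and is opened again in step 9.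
4. 10 ⇐ enone 7 ⇐ (R)‑linalool (1): ring C by ring‑closing metathesis with C1 bought; the acetyl group by epoxide opening with acetylide, hydration and elimination.
5. Ring order: C (step 1), B and A together (step 8), B opened (step 9), T (step 16). Stereocentres: C1 and the sec‑butyl centre bought, C7a/C3a/C4 relayed from C1 in step 8, C6 in step 15, the C(CH3)(prenyl) centre in step 19.

Key step: step 8

Remark: locants C1–C7a are those of the octahydro‑1H‑indene unit of the target (C1 and C4 carry CH3 and OH, C6 is the spiro carbon, C3a and C7a are the ring‑fusion carbons); the enolised triketone is drawn in the tautomer of the target, 24, 26 and 27 in one of their equilibrating enol forms; all starting materials are taken as purchasable.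

**Route**

Step 1
Reactants: 1 (R)-linalool [(3R)-3,7-dimethylocta-1,6-dien-3-ol]
Product: 2 (1R)-1-methylcyclopent-2-en-1-ol
Conditions: second-generation Grubbs catalyst RuCl2(=CHPh)(PCy3)(H2IMes) (1 mol %), CH2Cl2, 40 °C
Reagents that add atoms: none
Why: Ring-closing metathesis of the 1,6-diene closes ring C and expels 2-methylpropene, leaving the bought tertiary carbinol centre (C1 of the target) untouched.

Step 2
Reactants: 2 (1R)-1-methylcyclopent-2-en-1-ol
Product: 3 (1S,2R,5S)-2-methyl-6-oxabicyclo[3.1.0]hexan-2-ol (epoxide oxygen cis to OH)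
Conditions: VO(acac)2 (2 mol %), t-BuOOH, CH2Cl2, 0 °C to rt
Reagents that add atoms: tert-butyl hydroperoxide, CC(C)(C)OO
Why: Hydroxyl-directed vanadium-catalysed epoxidation of the allylic alcohol delivers oxygen syn to OH; both epoxide carbons become sp2 again in step 5, so this selectivity only serves to give a single compound.

Step 3
Reactants: 3 (1S,2R,5S)-2-methyl-6-oxabicyclo[3.1.0]hexan-2-ol
Product: 4 (1R,2S,3S)-3-ethynyl-1-methylcyclopentane-1,2-diol
Conditions: LiC≡CH·H2NCH2CH2NH2 (3 equiv), DMSO, rt to 40 °C; aq. NH4Cl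
Reagents that add atoms: lithium acetylide–ethylenediamine complex, [Li+].[C-]#C.NCCN
Why: SN2 opening of the epoxide by acetylide at the carbon remote from the quaternary carbinol (anti attack) places the two-carbon acetyl precursor on the future C3a.

Step 4
Reactants: 4 (1R,2S,3S)-3-ethynyl-1-methylcyclopentane-1,2-diol
Product: 5 1-[(1R,2S,3R)-2,3-dihydroxy-3-methylcyclopentyl]ethan-1-one
Conditions: Ph3PAuCl (2 mol %), AgSbF6 (2 mol %), H2O, 1,4-dioxane, 60 °C
Reagents that add atoms: water, O
Why: Gold-catalysed Markovnikov hydration of the terminal alkyne gives the methyl ketone, and the trans hydroxyl cannot reach the alkyne for an endo cyclisation.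

Step 5
Reactants: 5 1-[(1R,2S,3R)-2,3-dihydroxy-3-methylcyclopentyl]ethan-1-one
Product: 7 1-[(3R)-3-hydroxy-3-methylcyclopent-1-en-1-yl]ethan-1-one, via mesylate 6 (not isolated)
Conditions: MsCl (1.1 equiv), Et3N (3 equiv), CH2Cl2, 0 °C to rt
Reagents that add atoms: none
Why: Selective mesylation of the secondary alcohol followed by E1cB elimination of the β-mesyloxy ketone gives the γ-hydroxy enone, the tertiary alcohol being too hindered to react.

Step 6
Reactants: 8 2-(bromomethyl)prop-2-enoic acid
Product: 9 2-(bromomethyl)prop-2-enoyl chloride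
Conditions: (COCl)2, DMF (cat.), CH2Cl2, 0 °C to rt; used crude
Reagents that add atoms: oxalyl chloride, ClC(=O)C(Cl)=O
Why: Standard acid chloride formation through the Vilsmeier chloride.

Step 7
Reactants: 7 1-[(3R)-3-hydroxy-3-methylcyclopent-1-en-1-yl]ethan-1-one; 9 2-(bromomethyl)prop-2-enoyl chloride
Product: 10 (1R)-3-acetyl-1-methylcyclopent-2-en-1-yl 2-(bromomethyl)prop-2-enoate
Conditions: iPr2NEt (2 equiv), DMAP (10 mol %), CH2Cl2, −20 °C to rt
Reagents that add atoms: none
Why: DMAP-catalysed acylation of the tertiary alcohol installs the C5–C6–C7 unit as a temporary ester tether, with a hindered base so that the allylic bromide is not displaced.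

Step 8
Reactants: 10 (1R)-3-acetyl-1-methylcyclopent-2-en-1-yl 2-(bromomethyl)prop-2-enoate
Product: 13 (1R,3aS,4R,6R,7aS)-4-hydroxy-1,4-dimethyloctahydro-1H-indene-6-carboxylic acid 6,1-lactone, via allylsamarium diiodide 11 (not isolated), via keto methylene lactone 12 (not isolated)
Conditions: SmI2 (2.2 equiv), THF, −78 to −20 °C, slow addition of 10 (0.01 M); then t-BuOH (3 equiv), SmI2 (2.5 equiv), −20 °C to rt; aq. NH4Cl
Reagents that add atoms: none
Why: Proposed new method: SmI2 reduces the allylic C–Br bond of 10 to the 2-(alkoxycarbonyl)allyl samarium 11, whose terminal carbon adds within the ester tether to the enone β-carbon C7a (C7–C7a bond, double bond transposed to C6=C5); t-BuOH protonates the samarium enolate to ketone 12, whose C4 ketyl then adds to the terminal carbon C5 of the α-methylene lactone (C5–C4 bond), and the α-lactone radical is reduced and protonated at C6. The closest known reaction types are the Dreiding–Schmidt (Barbier) allylation with 2-(bromomethyl)acrylates and the SmI2 ketyl–olefin cyclisation onto unsaturated esters, run in sequence as in SmI2 radical–anionic cascades; new is their union through an intramolecular conjugate allylation. Lactone ring B closes 6-exo-trig (polar 1,4-addition onto the enone) and ring A closes 6-endo-trig (ketyl onto the CH2 terminus of the acrylate), giving a 2-oxabicyclo[3.3.1]nonanone fused to ring C. C7a is set by the tether (C7 is delivered cis to the C1 oxygen), C3a by protonation anti to the new C7 substituent and by the cis fusion that the second closure demands, and C4 by the chair–chair bicyclic transition state, in which the methyl group is exo and the samarium alkoxide endo, bridged to the lactone carbonyl, so that OH ends trans to H-3a; C6 is only a lactone bridgehead here and is set for good in step 15. The step needs 1,4- instead of 1,2-allylation and coupling instead of plain reduction: the tether allows a six-membered ring for the 1,4-mode but only an eight-membered one for the 1,2-mode, and the strongly radicophilic methylene lactone is held next to the ketone.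

Step 9
Reactants: 13 (1R,3aS,4R,6R,7aS)-4-hydroxy-1,4-dimethyloctahydro-1H-indene-6-carboxylic acid 6,1-lactone
Product: 14 methyl (1R,3aS,4R,6R,7aS)-1,4-dihydroxy-1,4-dimethyloctahydro-1H-indene-6-carboxylate
Conditions: NaOMe (0.2 equiv), MeOH, 0 °C to rt
Reagents that add atoms: methanol, CO
Why: Transesterification opens the strained bridged lactone (removal of the tether) and ring A relaxes to the chair with an equatorial ester; C6 is enolisable here and is reset in step 15.

Step 10
Reactants: 14 methyl (1R,3aS,4R,6R,7aS)-1,4-dihydroxy-1,4-dimethyloctahydro-1H-indene-6-carboxylate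
Product: 15 methyl (1R,3aS,4R,6R,7aS)-1,4-dimethyl-1,4-bis(trimethylsilyloxy)octahydro-1H-indene-6-carboxylate
Conditions: N-(trimethylsilyl)imidazole (4 equiv), CH2Cl2, 40 °C
Reagents that add atoms: N-(trimethylsilyl)imidazole, C[Si](C)(C)n1ccnc1
Why: Silylation of both tertiary alcohols removes the acidic protons for the enolate chemistry and blocks relactonisation.

Step 11
Reactants: 16 methyl acetoacetate; 17 prenyl bromide (1-bromo-3-methylbut-2-ene)
Product: 18 methyl 7-methyl-3-oxooct-6-enoate
Conditions: NaH, THF, 0 °C; n-BuLi, 0 °C; then 17, 0 °C to rt; aq. HCl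
Reagents that add atoms: none
Why: Weiler dianion alkylation takes place at the γ-carbon of the β-keto ester.

Step 12
Reactants: 18 methyl 7-methyl-3-oxooct-6-enoate
Product: 19 methyl (2E)-3-methoxy-7-methylocta-2,6-dienoate
Conditions: HC(OMe)3, H2SO4 (cat.), MeOH, rt
Reagents that add atoms: trimethyl orthoformate, COC(OC)OC
Why: Acid-catalysed ketalisation and loss of methanol give the thermodynamic (E)-β-methoxy enoate.

Step 13
Reactants: 19 methyl (2E)-3-methoxy-7-methylocta-2,6-dienoate
Product: 20 (2E)-3-methoxy-7-methylocta-2,6-dienoic acid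
Conditions: LiOH, THF/H2O, 50 °C; then aq. HCl to pH 3 at 0 °C
Reagents that add atoms: lithium hydroxide, [Li+].[OH-]
Why: Saponification, which the enol ether survives in base and on brief cold acidification.

Step 14
Reactants: 20 (2E)-3-methoxy-7-methylocta-2,6-dienoic acid
Product: 21 (2E)-3-methoxy-7-methylocta-2,6-dienoyl chloride
Conditions: 1-chloro-N,N,2-trimethylprop-1-en-1-amine (Ghosez reagent), CH2Cl2, 0 °C to rt; used crude
Reagents that add atoms: 1-chloro-N,N,2-trimethylprop-1-en-1-amine, CC(C)=C(Cl)N(C)C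
Why: Neutral acid chloride formation avoids HCl, which would add to the enol ether and the trisubstituted alkene.

Step 15
Reactants: 15 methyl (1R,3aS,4R,6R,7aS)-1,4-dimethyl-1,4-bis(trimethylsilyloxy)octahydro-1H-indene-6-carboxylate; 21 (2E)-3-methoxy-7-methylocta-2,6-dienoyl chloride
Product: 22 methyl (1R,3aS,4R,6S,7aS)-6-[(2E)-3-methoxy-7-methylocta-2,6-dienoyl]-1,4-dimethyl-1,4-bis(trimethylsilyloxy)octahydro-1H-indene-6-carboxylate
Conditions: LiN(iPr)2 (1.1 equiv), THF, −78 °C; the enolate is added to 21 (1.5 equiv) in THF at −78 °C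
Reagents that add atoms: none
Why: Claisen-type C-acylation of the ester enolate makes the quaternary spiro carbon C6, the acid chloride approaching the exocyclic enolate equatorially and anti to the axial C4 methyl group, so that the new ketone is cis to the C4 oxygen and the ester cis to the C4 methyl as the target requires.

Step 16
Reactants: 22 methyl (1R,3aS,4R,6S,7aS)-6-[(2E)-3-methoxy-7-methylocta-2,6-dienoyl]-1,4-dimethyl-1,4-bis(trimethylsilyloxy)octahydro-1H-indene-6-carboxylate
Product: 23 (1'R,3a'S,4'R,7a'S)-4-methoxy-1',4'-dimethyl-3-(3-methylbut-2-en-1-yl)-1',4'-bis(trimethylsilyloxy)octahydrospiro[cyclohex-4-ene-1,6'-indene]-2,6-dione (C2 carbonyl cis to the C4' methyl; C3 epimers)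
Conditions: LiN(SiMe3)2 (2.5 equiv), THF, −78 to 0 °C; aq. NH4Cl
Reagents that add atoms: none
Why: γ-Deprotonation of the β-methoxy enone and intramolecular Claisen attack on the ester (vinylogous Dieckmann condensation) close the six-membered ring T; the prenyl-bearing carbon is enolisable and its configuration is of no consequence here.

Step 17
Reactants: 23 (1'R,3a'S,4'R,7a'S)-4-methoxy-1',4'-dimethyl-3-(3-methylbut-2-en-1-yl)-1',4'-bis(trimethylsilyloxy)octahydrospiro[cyclohex-4-ene-1,6'-indene]-2,6-dione
Product: 24 (1'R,3a'S,4'R,7a'S)-1',4'-dihydroxy-1',4'-dimethyl-3-(3-methylbut-2-en-1-yl)octahydrospiro[cyclohexane-1,6'-indene]-2,4,6-trione (drawn as the 4-enol)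
Conditions: 2 M aq. HCl, THF, rt
Reagents that add atoms: water, O
Why: Acid hydrolysis of the vinylogous methyl ester and of both tertiary trimethylsilyl ethers.

Step 18
Reactants: 24 (1'R,3a'S,4'R,7a'S)-1',4'-dihydroxy-1',4'-dimethyl-3-(3-methylbut-2-en-1-yl)octahydrospiro[cyclohexane-1,6'-indene]-2,4,6-trione; 25 (S)-2-methylbutanoic acid
Product: 27 5-[(2S)-2-methylbutanoyl] derivative of 24 (drawn as a dienol), via enol ester 26 (not isolated)
Conditions: DCC (1.1 equiv), DMAP (1.2 equiv), CH2Cl2, 0 °C to rt
Reagents that add atoms: none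
Why: Steglich O-acylation of the enol and DMAP-mediated O-to-C acyl migration (as in the C-acylation of cyclic 1,3-diones) put the acyl group on the only unsubstituted carbon of ring T; the sec-butyl stereocentre is bought.

Step 19
Reactants: 27 5-[(2S)-2-methylbutanoyl] derivative of 24
Product: 28 target
Conditions: NaOMe (2.5 equiv), MeI (1.5 equiv), MeOH, 0 °C to rt
Reagents that add atoms: iodomethane, CI
Why: C-Methylation of the dianion of the enolised triketone at its only C–H carbon, the usual last step for dearomatised acylphloroglucinols; iodomethane should come from the face of ring T on the side of C7, whose neighbour C7a is only a CH, and not from the side of C5 with the fully substituted C4, which sets the C(CH3)(prenyl) centre.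

**Compound list**

1 | (R)-linalool, (3R)-3,7-dimethylocta-1,6-dien-3-ol | CC(C)=CCC[C@@](C)(O)C=C | starting material
2 | (1R)-1-methylcyclopent-2-en-1-ol | C[C@]1(O)C=CCC1 | intermediate
3 | (1S,2R,5S)-2-methyl-6-oxabicyclo[3.1.0]hexan-2-ol (epoxide cis to OH) | C[C@@]1(O)CC[C@@H]2O[C@H]12 | intermediate
4 | (1R,2S,3S)-3-ethynyl-1-methylcyclopentane-1,2-diol | C[C@@]1(O)CC[C@@H](C#C)[C@@H]1O | intermediate
5 | 1-[(1R,2S,3R)-2,3-dihydroxy-3-methylcyclopentyl]ethan-1-one | C[C@@]1(O)CC[C@@H](C(C)=O)[C@@H]1O | intermediate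
6 | mesylate of the secondary alcohol of 5 | C[C@@]1(O)CC[C@@H](C(C)=O)[C@@H]1OS(C)(=O)=O | intermediate
7 | 1-[(3R)-3-hydroxy-3-methylcyclopent-1-en-1-yl]ethan-1-one | CC(=O)C1=C[C@](C)(O)CC1 | intermediate
8 | 2-(bromomethyl)prop-2-enoic acid | C=C(CBr)C(=O)O | starting material
9 | 2-(bromomethyl)prop-2-enoyl chloride | C=C(CBr)C(Cl)=O | intermediate
10 | (1R)-3-acetyl-1-methylcyclopent-2-en-1-yl 2-(bromomethyl)prop-2-enoate | CC(=O)C1=C[C@](C)(OC(=O)C(=C)CBr)CC1 | intermediate
11 | {2-[({(1R)-3-acetyl-1-methylcyclopent-2-en-1-yl}oxy)carbonyl]prop-2-en-1-yl}samarium diiodide | CC(=O)C1=C[C@](C)(OC(=O)C(=C)C[Sm](I)I)CC1 | intermediate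
12 | 5-acetyl-7a-methyl-3-methylidenehexahydrocyclopenta[b]pyran-2(3H)-one, cis ring fusion, acetyl cis to the lactone CH2 (configured as 13 at the future C1, C3a, C7a) | CC(=O)[C@H]1CC[C@@]2(C)OC(=O)C(=C)C[C@@H]12 | intermediate
13 | (1R,3aS,4R,6R,7aS)-4-hydroxy-1,4-dimethyloctahydro-1H-indene-6-carboxylic acid 6,1-lactone | C[C@@]1(O)C[C@H]2C[C@H]3[C@@H]1CC[C@@]3(C)OC2=O | intermediate
14 | methyl (1R,3aS,4R,6R,7aS)-1,4-dihydroxy-1,4-dimethyloctahydro-1H-indene-6-carboxylate | COC(=O)[C@@H]1C[C@H]2[C@H](CC[C@@]2(C)O)[C@](C)(O)C1 | intermediate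
15 | methyl (1R,3aS,4R,6R,7aS)-1,4-dimethyl-1,4-bis(trimethylsilyloxy)octahydro-1H-indene-6-carboxylate | COC(=O)[C@@H]1C[C@H]2[C@H](CC[C@@]2(C)O[Si](C)(C)C)[C@](C)(O[Si](C)(C)C)C1 | intermediate
16 | methyl acetoacetate | COC(=O)CC(C)=O | starting material
17 | prenyl bromide, 1-bromo-3-methylbut-2-ene | CC(C)=CCBr | starting material
18 | methyl 7-methyl-3-oxooct-6-enoate | COC(=O)CC(=O)CCC=C(C)C | intermediate
19 | methyl (2E)-3-methoxy-7-methylocta-2,6-dienoate | COC(=O)/C=C(/OC)CCC=C(C)C | intermediate
20 | (2E)-3-methoxy-7-methylocta-2,6-dienoic acid | OC(=O)/C=C(/OC)CCC=C(C)C | intermediate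
21 | (2E)-3-methoxy-7-methylocta-2,6-dienoyl chloride | ClC(=O)/C=C(/OC)CCC=C(C)C | intermediate
22 | methyl (1R,3aS,4R,6S,7aS)-6-[(2E)-3-methoxy-7-methylocta-2,6-dienoyl]-1,4-dimethyl-1,4-bis(trimethylsilyloxy)octahydro-1H-indene-6-carboxylate | COC(=O)[C@@]1(C(=O)/C=C(/OC)CCC=C(C)C)C[C@H]2[C@H](CC[C@@]2(C)O[Si](C)(C)C)[C@](C)(O[Si](C)(C)C)C1 | intermediate
23 | (1'R,3a'S,4'R,7a'S)-4-methoxy-1',4'-dimethyl-3-(3-methylbut-2-en-1-yl)-1',4'-bis(trimethylsilyloxy)octahydrospiro[cyclohex-4-ene-1,6'-indene]-2,6-dione (C2 carbonyl cis to the C4' methyl; C3 epimers) | COC1=CC(=O)[C@@]2(C[C@H]3[C@H](CC[C@@]3(C)O[Si](C)(C)C)[C@](C)(O[Si](C)(C)C)C2)C(=O)C1CC=C(C)C | intermediate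
24 | (1'R,3a'S,4'R,7a'S)-1',4'-dihydroxy-1',4'-dimethyl-3-(3-methylbut-2-en-1-yl)octahydrospiro[cyclohexane-1,6'-indene]-2,4,6-trione (4-enol drawn) | OC1=C(CC=C(C)C)C(=O)[C@]2(C[C@H]3[C@H](CC[C@@]3(C)O)[C@](C)(O)C2)C(=O)C1 | intermediate
25 | (S)-2-methylbutanoic acid | CC[C@H](C)C(=O)O | starting material
26 | enol (2S)-2-methylbutanoate of 24 | CC[C@H](C)C(=O)OC1=C(CC=C(C)C)C(=O)[C@]2(C[C@H]3[C@H](CC[C@@]3(C)O)[C@](C)(O)C2)C(=O)C1 | intermediate
27 | 5-[(2S)-2-methylbutanoyl] derivative of 24 (dienol drawn) | CC[C@H](C)C(=O)C1=C(O)C(CC=C(C)C)=C(O)[C@]2(C[C@H]3[C@H](CC[C@@]3(C)O)[C@](C)(O)C2)C1=O | intermediate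
28 | target | CC[C@H](C)C(=O)C1=C(O)[C@@](C)(CC=C(C)C)C(=O)[C@]2(C[C@H]3[C@H](CC[C@@]3(C)O)[C@](C)(O)C2)C1=O | target

**Count and risks**

Total step count: 19. Longest linear sequence: 14 steps (steps 1–5, 7–10, 15–19).

Steps most likely to fail:

Step 8 (bears the label). What may go wrong: the allylsamarium is protonated or adds 1,2 to the ketone of a second molecule before it cyclises, or the second stage reduces the methylene lactone without closing ring A. Fallback, setting out from 7 and coming back at 13: the tertiary alcohol 7 is esterified (2,4,6-trichlorobenzoyl chloride, Et3N, DMAP) with 2-[(trimethylsilyl)methyl]prop-2-enoic acid F1, itself made by LiOH hydrolysis of the commercial ethyl ester, to give the allylsilane ester F2. TiCl4 in CH2Cl2 at −78 °C then brings about an intramolecular Hosomi–Sakurai conjugate allylation, which forms the C7–C7a bond and gives 12, now isolated. SmI2 and t-BuOH in THF close ring A by the ketone–acrylate ketyl–olefin cyclisation alone and give 13. The two bonds are then made in two operations, each by a reaction type with close precedent.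

Step 15. What may go wrong: O-acylation of the hindered enolate, proton transfer from the enolisable acid chloride to the enolate, or loss of the equatorial preference. Fallback, setting out from 15 and 19 and coming back at 22: ester 19 is reduced with i-Bu2AlH to the allylic alcohol F3 and oxidised with MnO2 to the aldehyde F4. The lithium enolate of 15 adds to F4 in an aldol reaction (same equatorial approach, no O-acylation, no acidic acyl halide) to give the β-hydroxy ester F5, and Dess–Martin periodinane oxidises F5 to 22.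

Step 19. What may go wrong: poor facial selectivity in the methylation, because the two flanks of the spiro carbon differ only beyond their CH2 groups and ring A cannot adopt a strain-free chair, or competing O-methylation. Fallback, setting out from 15 and coming back at 28: the order of the two alkylations is exchanged so that the last one is a catalyst-controlled C–C bond formation. Methyl 3-oxopentanoate is taken through the operations of steps 12 to 14 to the enol ether ester F6, the acid F7 and the acid chloride F8. 15 and F8 give the β-keto ester F9 (as step 15), then the spiro enol ether F10 (as step 16), the methyl trione diol F11 (as step 17) and, with 25, the acyl methyl trione F12 (as step 18). A Tsuji–Trost asymmetric allylic alkylation (Pd2(dba)3 as source of zerovalent palladium, a Trost bisphosphine ligand of the matching hand, prenyl methyl carbonate, CH2Cl2) then attaches the prenyl group through its unsubstituted terminus to the methyl-bearing carbon and gives 28 with the quaternary centre under ligand control.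

Further compounds
F1 | step 8 | 2-[(trimethylsilyl)methyl]prop-2-enoic acid | C=C(C[Si](C)(C)C)C(=O)O
F2 | step 8 | (1R)-3-acetyl-1-methylcyclopent-2-en-1-yl 2-[(trimethylsilyl)methyl]prop-2-enoate | CC(=O)C1=C[C@](C)(OC(=O)C(=C)C[Si](C)(C)C)CC1
F3 | step 15 | (2E)-3-methoxy-7-methylocta-2,6-dien-1-ol | OC/C=C(/OC)CCC=C(C)C
F4 | step 15 | (2E)-3-methoxy-7-methylocta-2,6-dienal | O=C/C=C(/OC)CCC=C(C)C
F5 | step 15 | methyl (1R,3aS,4R,6S,7aS)-6-[(2E)-1-hydroxy-3-methoxy-7-methylocta-2,6-dien-1-yl]-1,4-dimethyl-1,4-bis(trimethylsilyloxy)octahydro-1H-indene-6-carboxylate (carbinol epimers) | COC(=O)[C@@]1(C(O)/C=C(/OC)CCC=C(C)C)C[C@H]2[C@H](CC[C@@]2(C)O[Si](C)(C)C)[C@](C)(O[Si](C)(C)C)C1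
F6 | step 19 | methyl (2E)-3-methoxypent-2-enoate | COC(=O)/C=C(/OC)CC
F7 | step 19 | (2E)-3-methoxypent-2-enoic acid | OC(=O)/C=C(/OC)CC
F8 | step 19 | (2E)-3-methoxypent-2-enoyl chloride | ClC(=O)/C=C(/OC)CC
F9 | step 19 | methyl (1R,3aS,4R,6S,7aS)-6-[(2E)-3-methoxypent-2-enoyl]-1,4-dimethyl-1,4-bis(trimethylsilyloxy)octahydro-1H-indene-6-carboxylate | COC(=O)[C@@]1(C(=O)/C=C(/OC)CC)C[C@H]2[C@H](CC[C@@]2(C)O[Si](C)(C)C)[C@](C)(O[Si](C)(C)C)C1
F10 | step 19 | (1'R,3a'S,4'R,7a'S)-4-methoxy-1',3,4'-trimethyl-1',4'-bis(trimethylsilyloxy)octahydrospiro[cyclohex-4-ene-1,6'-indene]-2,6-dione (C3 epimers) | COC1=CC(=O)[C@@]2(C[C@H]3[C@H](CC[C@@]3(C)O[Si](C)(C)C)[C@](C)(O[Si](C)(C)C)C2)C(=O)C1C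
F11 | step 19 | (1'R,3a'S,4'R,7a'S)-1',4'-dihydroxy-1',3,4'-trimethyloctahydrospiro[cyclohexane-1,6'-indene]-2,4,6-trione (4-enol drawn) | OC1=C(C)C(=O)[C@]2(C[C@H]3[C@H](CC[C@@]3(C)O)[C@](C)(O)C2)C(=O)C1
F12 | step 19 | 5-[(2S)-2-methylbutanoyl] derivative of F11 (dienol drawn) | CC[C@H](C)C(=O)C1=C(O)C(C)=C(O)[C@]2(C[C@H]3[C@H](CC[C@@]3(C)O)[C@](C)(O)C2)C1=O
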